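The oxolane (O bridging C7 and C10) carries C11 on C10; raising C11 to the carboxyl level lets O7 be acylated by C11, so the five-membered ether maps onto a six-membered lactone from 2-deoxy-D-glucose (C4–C9, with C5, C6, C7 preset) plus a two-carbon Wittig unit (C10, C11). The precursor 10 is this δ-lactone with a triflate on C10, cis to the C7 side chain, O6 silylated and O4/O5 as acetonide. Methanolysis releases the O7 alkoxide, which displaces the triflate with inversion: one operation forms the O7–C10 bond, closes the cis-oxolane, sets C10 and leaves C11 as an ester for the methyl carbinol. Propiolate-derived lactone and caffeate follow.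

Key step: step 7

Remark: locants C1–C12 follow the target chain (C1 lactone carbonyl, C12 methyl). Read from its SMILES the target is 5R,6S,7R,10S,11S with a 2,5-cis oxolane, so the hydroxy lactone must be 10R (hydroxyl cis to the C7 side chain) before the inverting closure.
Assumption: the (+)-(2R,8aS)-oxaziridine and the substrate favour the same face of the lactone enolate; if the pairing proves mismatched, its antipode takes its place.

Step 1
Reactants: 1 2-deoxy-D-glucose; 2 ethyl (triphenylphosphoranylidene)acetate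
Product: 3 ethyl (2E,5R,6S,7R)-5,6,7,8-tetrahydroxyoct-2-enoate
Conditions: 2 (1.2 equiv), THF, reflux
Reagents that add atoms: none
Why: Wittig olefination: the stabilised ylide traps the open-chain aldehyde that equilibrates with the lactol and gives the E-enoate under neutral conditions, under which the free hydroxyls should not add to the enoate.

Step 2
Reactants: 3 ethyl (2E,5R,6S,7R)-5,6,7,8-tetrahydroxyoct-2-enoate
Product: 5 (6R)-6-[(1R,2R)-1,2,3-trihydroxypropyl]oxan-2-one, via saturated tetraol ester 4 (not isolated)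
Conditions: H2 (1 atm), 10% Pd/C, EtOH, rt; filter; then p-toluenesulfonic acid monohydrate (cat.), MeCN, 50 °C, EtOH distilled off
Reagents that add atoms: none
Why: Catalytic hydrogenation of the conjugated alkene followed by acid-catalysed lactonisation: O7 is the only hydroxyl δ to the ester, so the six-membered lactone is the one unstrained ring available, and no stereocentre is touched.

Step 3
Reactants: 5 (6R)-6-[(1R,2R)-1,2,3-trihydroxypropyl]oxan-2-one
Product: 6 (6R)-6-{(S)-[(4R)-2,2-dimethyl-1,3-dioxolan-4-yl](hydroxy)methyl}oxan-2-one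
Conditions: 2-methoxypropene (1.3 equiv), pyridinium p-toluenesulfonate (cat.), DMF, 0 °C
Reagents that add atoms: 2-methoxypropene, COC(C)=C
Why: Kinetic acetalisation with an enol ether: the primary O4 hydroxyl reacts first and the mixed acetal closes to the five-membered dioxolane on O5, while the single equivalent of methanol formed at 0 °C should leave the lactone intact.

Step 4
Reactants: 6 (6R)-6-{(S)-[(4R)-2,2-dimethyl-1,3-dioxolan-4-yl](hydroxy)methyl}oxan-2-one
Product: 7 (6R)-6-{(S)-[(tert-butyldimethylsilyl)oxy][(4R)-2,2-dimethyl-1,3-dioxolan-4-yl]methyl}oxan-2-one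
Conditions: TBSOTf, 2,6-lutidine, CH2Cl2, −78 to 0 °C
Reagents that add atoms: tert-butyldimethylsilyl trifluoromethanesulfonate, CC(C)(C)[Si](C)(C)OS(=O)(=O)C(F)(F)F
Why: Silylation with a silyl triflate and a hindered base protects the one remaining, hindered secondary hydroxyl (O6) without enolising the lactone.

Step 5
Reactants: 7 (6R)-6-{(S)-[(tert-butyldimethylsilyl)oxy][(4R)-2,2-dimethyl-1,3-dioxolan-4-yl]methyl}oxan-2-one
Product: 9 (3R,6R)-6-{(S)-[(tert-butyldimethylsilyl)oxy][(4R)-2,2-dimethyl-1,3-dioxolan-4-yl]methyl}-3-hydroxyoxan-2-one, via sodium enolate 8 (not isolated)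
Conditions: NaN(SiMe3)2, THF, −78 °C; then (+)-(2R,8aS)-(camphorsulfonyl)oxaziridine, −78 °C; NH4Cl aq.
Reagents that add atoms: (+)-(2R,8aS)-(camphorsulfonyl)oxaziridine, CC1(C)[C@@H]2CC[C@]13CS(=O)(=O)N4O[C@@]34C2
Why: Davis enolate hydroxylation: oxygen transfer to C10 through a chair-like transition state (axial attack on the half-chair enolate with the C7 side chain equatorial) gives the 10R alcohol cis to the side chain, and the enantiopure oxaziridine is chosen so that reagent control reinforces this weak 1,4-induction.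

Step 6
Reactants: 9 (3R,6R)-6-{(S)-[(tert-butyldimethylsilyl)oxy][(4R)-2,2-dimethyl-1,3-dioxolan-4-yl]methyl}-3-hydroxyoxan-2-one
Product: 10 (3R,6R)-6-{(S)-[(tert-butyldimethylsilyl)oxy][(4R)-2,2-dimethyl-1,3-dioxolan-4-yl]methyl}-2-oxooxan-3-yl trifluoromethanesulfonate
Conditions: Tf2O, pyridine, CH2Cl2, −40 to −10 °C
Reagents that add atoms: trifluoromethanesulfonic anhydride, O=S(=O)(OS(=O)(=O)C(F)(F)F)C(F)(F)F
Why: O-Sulfonylation of the α-hydroxy lactone with retention at C10; a triflate next to a carbonyl resists ionisation, so the product should survive a cold work-up and be carried on at once.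

Step 7
Reactants: 10 (3R,6R)-6-{(S)-[(tert-butyldimethylsilyl)oxy][(4R)-2,2-dimethyl-1,3-dioxolan-4-yl]methyl}-2-oxooxan-3-yl trifluoromethanesulfonate
Product: 12 methyl (2S,5R)-5-{(S)-[(tert-butyldimethylsilyl)oxy][(4R)-2,2-dimethyl-1,3-dioxolan-4-yl]methyl}oxolane-2-carboxylate, via ring-opened hydroxy ester triflate 11 (not isolated)
Conditions: K2CO3 (1.5 equiv), MeOH, −20 to 0 °C
Reagents that add atoms: methanol, CO
Why: Methoxide adds to the lactone carbonyl C11 and the tetrahedral adduct collapses to the methyl ester 11, which frees O7 as an alkoxide four atoms away from the triflate-bearing C10. The alkoxide then attacks C10 from the rear in an intramolecular Williamson etherification, 5-exo-tet, which makes the O7–C10 bond and the oxolane; the closest known reaction type is the base-induced contraction of α-triflyloxy aldono-δ-lactones to 2,5-anhydro aldonate esters. C10 is the one stereocentre set here: SN2 inversion turns 10R into 10S, so the cis relationship of triflate and C7 side chain in 10 becomes the 2,5-cis oxolane, with C7 untouched. The step needs ring-opening to outrun enolisation of the triflyloxy lactone (epimerisation or elimination) and closure through O7 to outrun migration of the O6 silyl group; the high SN2 reactivity of a triflate next to a carbonyl and the low temperature should secure both. The ester is taken out of the base promptly so that C10 is not epimerised afterwards.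

Step 8
Reactants: 12 methyl (2S,5R)-5-{(S)-[(tert-butyldimethylsilyl)oxy][(4R)-2,2-dimethyl-1,3-dioxolan-4-yl]methyl}oxolane-2-carboxylate
Product: 14 1-[(2S,5R)-5-{(S)-[(tert-butyldimethylsilyl)oxy][(4R)-2,2-dimethyl-1,3-dioxolan-4-yl]methyl}oxolan-2-yl]ethan-1-one, via Weinreb amide 13 (not isolated)
Conditions: MeNH(OMe)·HCl, iPrMgCl, THF, −20 °C; then MeMgBr, −20 to 0 °C; NH4Cl aq.
Reagents that add atoms: methylmagnesium bromide, C[Mg]Br; N,O-dimethylhydroxylamine hydrochloride, CNOC.Cl (atoms held in 13 only, lost again in 14)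
Why: Ester-to-Weinreb-amide exchange with the chloromagnesium amide followed by Weinreb ketone synthesis: the magnesium-chelated tetrahedral adduct survives until the quench, so over-addition and base-induced epimerisation at C10 are avoided.

Step 9
Reactants: 14 1-[(2S,5R)-5-{(S)-[(tert-butyldimethylsilyl)oxy][(4R)-2,2-dimethyl-1,3-dioxolan-4-yl]methyl}oxolan-2-yl]ethan-1-one
Product: 15 (1S)-1-[(2S,5R)-5-{(S)-[(tert-butyldimethylsilyl)oxy][(4R)-2,2-dimethyl-1,3-dioxolan-4-yl]methyl}oxolan-2-yl]ethan-1-ol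
Conditions: (R)-2-methyl-CBS-oxazaborolidine [(3aR)-1-methyl-3,3-diphenyltetrahydro-1H,3H-pyrrolo[1,2-c][1,3,2]oxazaborole] (10 mol %), BH3·SMe2, THF, −20 °C; MeOH quench
Reagents that add atoms: none
Why: Corey–Bakshi–Shibata reduction: with the oxolanyl carbon as the large and methyl as the small group the (R)-catalyst should deliver hydride to the face that gives 11S, which is also the Felkin–Anh face of this α-alkoxy ketone, so catalyst and substrate are expected to be matched.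

Step 10
Reactants: 15 (1S)-1-[(2S,5R)-5-{(S)-[(tert-butyldimethylsilyl)oxy][(4R)-2,2-dimethyl-1,3-dioxolan-4-yl]methyl}oxolan-2-yl]ethan-1-ol
Product: 16 (2R,3R)-3-[(tert-butyldimethylsilyl)oxy]-3-{(2R,5S)-5-[(1S)-1-hydroxyethyl]oxolan-2-yl}propane-1,2-diol
Conditions: AcOH/H2O (4:1), 35 °C
Reagents that add atoms: none
Why: Acid-catalysed acetal hydrolysis: the terminal dioxolane is cleaved by aqueous acetic acid well before a hindered secondary tert-butyldimethylsilyl ether.

Step 11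
Reactants: 16 (2R,3R)-3-[(tert-butyldimethylsilyl)oxy]-3-{(2R,5S)-5-[(1S)-1-hydroxyethyl]oxolan-2-yl}propane-1,2-diol
Product: 18 (1S)-1-[(2S,5R)-5-{(S)-[(tert-butyldimethylsilyl)oxy][(2R)-oxiran-2-yl]methyl}oxolan-2-yl]ethan-1-ol, via primary tosylate 17 (not isolated)
Conditions: TsCl, Et3N, Bu2SnO (cat.), CH2Cl2, 0 °C to rt; then K2CO3, MeOH, 0 °C
Reagents that add atoms: p-toluenesulfonyl chloride, Cc1ccc(cc1)S(Cl)(=O)=O (atoms held in 17 only, lost again in 18)
Why: Stannylene-acetal-directed sulfonylation picks the primary hydroxyl of the 1,2-diol and the C5 alkoxide then closes the oxirane by 3-exo-tet displacement at C4 (intramolecular Williamson), so no bond to C5 is broken and its configuration is kept.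

Step 12
Reactants: 19 caffeic acid
Product: 21 (2E)-3-{3,4-bis[(tert-butyldimethylsilyl)oxy]phenyl}prop-2-enoic acid, via tris-silyl derivative 20 (not isolated)
Conditions: TBSCl (3.5 equiv), imidazole, DMF, rt; then AcOH/THF/H2O, rt
Reagents that add atoms: tert-butyldimethylsilyl chloride, CC(C)(C)[Si](C)(C)Cl
Why: Silyl ether formation on both phenols and the acid, then selective hydrolysis of the far more labile silyl ester, frees the carboxylic acid for coupling.

Step 13
Reactants: 18 (1S)-1-[(2S,5R)-5-{(S)-[(tert-butyldimethylsilyl)oxy][(2R)-oxiran-2-yl]methyl}oxolan-2-yl]ethan-1-ol; 21 (2E)-3-{3,4-bis[(tert-butyldimethylsilyl)oxy]phenyl}prop-2-enoic acid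
Product: 22 (1S)-1-[(2S,5R)-5-{(S)-[(tert-butyldimethylsilyl)oxy][(2R)-oxiran-2-yl]methyl}oxolan-2-yl]ethyl (2E)-3-{3,4-bis[(tert-butyldimethylsilyl)oxy]phenyl}prop-2-enoate
Conditions: DCC, 4-(dimethylamino)pyridine (cat.), CH2Cl2, 0 °C to rt
Reagents that add atoms: none
Why: Steglich esterification acylates the only free hydroxyl (C11) with retention, and the mild carbodiimide conditions should leave the oxirane and the silyl ethers untouched.

Step 14
Reactants: 22 (1S)-1-[(2S,5R)-5-{(S)-[(tert-butyldimethylsilyl)oxy][(2R)-oxiran-2-yl]methyl}oxolan-2-yl]ethyl (2E)-3-{3,4-bis[(tert-butyldimethylsilyl)oxy]phenyl}prop-2-enoate; 23 ethyl propiolate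
Product: 25 ethyl (5R,6R)-6-[(tert-butyldimethylsilyl)oxy]-6-{(2R,5S)-5-[(1S)-1-{[(2E)-3-{3,4-bis[(tert-butyldimethylsilyl)oxy]phenyl}prop-2-enoyl]oxy}ethyl]oxolan-2-yl}-5-hydroxyhex-2-ynoate, via lithium acetylide 24 (not isolated)
Conditions: 23, n-BuLi, THF, −78 °C; then BF3·OEt2, then 22, −78 °C; NH4Cl aq.
Reagents that add atoms: none
Why: Yamaguchi–Hirao alkynylation: BF3 activates the oxirane, the lithium acetylide attacks the unsubstituted C4 by SN2, C5 keeps its configuration, and at −78 °C the caffeate ester and the silyl ethers are spectators.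

Step 15
Reactants: 25 ethyl (5R,6R)-6-[(tert-butyldimethylsilyl)oxy]-6-{(2R,5S)-5-[(1S)-1-{[(2E)-3-{3,4-bis[(tert-butyldimethylsilyl)oxy]phenyl}prop-2-enoyl]oxy}ethyl]oxolan-2-yl}-5-hydroxyhex-2-ynoate
Product: 27 (1S)-1-[(2S,5R)-5-{(S)-[(tert-butyldimethylsilyl)oxy][(2R)-6-oxo-3,6-dihydro-2H-pyran-2-yl]methyl}oxolan-2-yl]ethyl (2E)-3-{3,4-bis[(tert-butyldimethylsilyl)oxy]phenyl}prop-2-enoate, via Z-hydroxy enoate 26 (not isolated)
Conditions: H2 (1 atm), 5% Pd/CaCO3 poisoned with Pb(OAc)2 (Lindlar catalyst), quinoline, EtOAc, rt; then pyridinium p-toluenesulfonate (cat.), toluene, 60 °C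
Reagents that add atoms: none
Why: Lindlar semihydrogenation gives the Z-enoate without reducing the caffeate alkene, and the Z geometry brings the C5 hydroxyl next to the ester so that acid-catalysed lactonisation closes the 5,6-dihydro-2H-pyran-2-one.

Step 16
Reactants: 27 (1S)-1-[(2S,5R)-5-{(S)-[(tert-butyldimethylsilyl)oxy][(2R)-6-oxo-3,6-dihydro-2H-pyran-2-yl]methyl}oxolan-2-yl]ethyl (2E)-3-{3,4-bis[(tert-butyldimethylsilyl)oxy]phenyl}prop-2-enoate
Product: 28 (1S)-1-[(2S,5R)-5-{(S)-hydroxy[(2R)-6-oxo-3,6-dihydro-2H-pyran-2-yl]methyl}oxolan-2-yl]ethyl (2E)-3-(3,4-dihydroxyphenyl)prop-2-enoate (target, CNP0300981.1)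
Conditions: Bu4NF, AcOH (1:1), THF, 0 °C to rt
Reagents that add atoms: none
Why: Fluoride-induced desilylation cleaves the two aryl and the one alkyl silyl ether in a single operation, the acetic acid buffer keeping the enoate lactone, the caffeate and the catechol away from basic fluoride.

Compound list
1 | 2-deoxy-D-glucose | O=CC[C@@H](O)[C@H](O)[C@H](O)CO | starting material
2 | ethyl (triphenylphosphoranylidene)acetate | CCOC(=O)C=P(c1ccccc1)(c1ccccc1)c1ccccc1 | starting material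
3 | ethyl (2E,5R,6S,7R)-5,6,7,8-tetrahydroxyoct-2-enoate | CCOC(=O)/C=C/C[C@@H](O)[C@H](O)[C@H](O)CO | intermediate
4 | ethyl (5R,6S,7R)-5,6,7,8-tetrahydroxyoctanoate | CCOC(=O)CCC[C@@H](O)[C@H](O)[C@H](O)CO | intermediate (not isolated)
5 | (6R)-6-[(1R,2R)-1,2,3-trihydroxypropyl]oxan-2-one | O=C1CCC[C@H]([C@H](O)[C@H](O)CO)O1 | intermediate
6 | (6R)-6-{(S)-[(4R)-2,2-dimethyl-1,3-dioxolan-4-yl](hydroxy)methyl}oxan-2-one | O=C1CCC[C@H]([C@H](O)[C@H]2COC(C)(C)O2)O1 | intermediate
7 | (6R)-6-{(S)-[(tert-butyldimethylsilyl)oxy][(4R)-2,2-dimethyl-1,3-dioxolan-4-yl]methyl}oxan-2-one | O=C1CCC[C@H]([C@H](O[Si](C)(C)C(C)(C)C)[C@H]2COC(C)(C)O2)O1 | intermediate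
8 | sodium enolate of 7 (sodium 6-substituted 5,6-dihydro-4H-pyran-2-olate, 6R) | [Na+].[O-]C1=CCC[C@H]([C@H](O[Si](C)(C)C(C)(C)C)[C@H]2COC(C)(C)O2)O1 | intermediate (not isolated)
9 | (3R,6R)-6-{(S)-[(tert-butyldimethylsilyl)oxy][(4R)-2,2-dimethyl-1,3-dioxolan-4-yl]methyl}-3-hydroxyoxan-2-one | O=C1[C@H](O)CC[C@H]([C@H](O[Si](C)(C)C(C)(C)C)[C@H]2COC(C)(C)O2)O1 | intermediate
10 | (3R,6R)-6-{(S)-[(tert-butyldimethylsilyl)oxy][(4R)-2,2-dimethyl-1,3-dioxolan-4-yl]methyl}-2-oxooxan-3-yl trifluoromethanesulfonate | O=C1[C@H](OS(=O)(=O)C(F)(F)F)CC[C@H]([C@H](O[Si](C)(C)C(C)(C)C)[C@H]2COC(C)(C)O2)O1 | intermediate (key-step precursor)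
11 | methyl (2R,5R,6S)-6-[(tert-butyldimethylsilyl)oxy]-6-[(4R)-2,2-dimethyl-1,3-dioxolan-4-yl]-5-hydroxy-2-[(trifluoromethanesulfonyl)oxy]hexanoate (present as its alkoxide) | COC(=O)[C@H](OS(=O)(=O)C(F)(F)F)CC[C@@H](O)[C@H](O[Si](C)(C)C(C)(C)C)[C@H]1COC(C)(C)O1 | intermediate (not isolated)
12 | methyl (2S,5R)-5-{(S)-[(tert-butyldimethylsilyl)oxy][(4R)-2,2-dimethyl-1,3-dioxolan-4-yl]methyl}oxolane-2-carboxylate | COC(=O)[C@@H]1CC[C@H]([C@H](O[Si](C)(C)C(C)(C)C)[C@H]2COC(C)(C)O2)O1 | intermediate (key-step product)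
13 | (2S,5R)-5-{(S)-[(tert-butyldimethylsilyl)oxy][(4R)-2,2-dimethyl-1,3-dioxolan-4-yl]methyl}-N-methoxy-N-methyloxolane-2-carboxamide | CON(C)C(=O)[C@@H]1CC[C@H]([C@H](O[Si](C)(C)C(C)(C)C)[C@H]2COC(C)(C)O2)O1 | intermediate (not isolated)
14 | 1-[(2S,5R)-5-{(S)-[(tert-butyldimethylsilyl)oxy][(4R)-2,2-dimethyl-1,3-dioxolan-4-yl]methyl}oxolan-2-yl]ethan-1-one | CC(=O)[C@@H]1CC[C@H]([C@H](O[Si](C)(C)C(C)(C)C)[C@H]2COC(C)(C)O2)O1 | intermediate
15 | (1S)-1-[(2S,5R)-5-{(S)-[(tert-butyldimethylsilyl)oxy][(4R)-2,2-dimethyl-1,3-dioxolan-4-yl]methyl}oxolan-2-yl]ethan-1-ol | C[C@H](O)[C@@H]1CC[C@H]([C@H](O[Si](C)(C)C(C)(C)C)[C@H]2COC(C)(C)O2)O1 | intermediate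
16 | (2R,3R)-3-[(tert-butyldimethylsilyl)oxy]-3-{(2R,5S)-5-[(1S)-1-hydroxyethyl]oxolan-2-yl}propane-1,2-diol | C[C@H](O)[C@@H]1CC[C@H]([C@H](O[Si](C)(C)C(C)(C)C)[C@H](O)CO)O1 | intermediate
17 | (2R,3R)-3-[(tert-butyldimethylsilyl)oxy]-2-hydroxy-3-{(2R,5S)-5-[(1S)-1-hydroxyethyl]oxolan-2-yl}propyl 4-methylbenzenesulfonate | C[C@H](O)[C@@H]1CC[C@H]([C@H](O[Si](C)(C)C(C)(C)C)[C@H](O)COS(=O)(=O)c2ccc(C)cc2)O1 | intermediate (not isolated)
18 | (1S)-1-[(2S,5R)-5-{(S)-[(tert-butyldimethylsilyl)oxy][(2R)-oxiran-2-yl]methyl}oxolan-2-yl]ethan-1-ol | C[C@H](O)[C@@H]1CC[C@H]([C@H](O[Si](C)(C)C(C)(C)C)[C@H]2CO2)O1 | intermediate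
19 | caffeic acid | OC(=O)/C=C/c1ccc(O)c(O)c1 | starting material
20 | tert-butyldimethylsilyl (2E)-3-{3,4-bis[(tert-butyldimethylsilyl)oxy]phenyl}prop-2-enoate | CC(C)(C)[Si](C)(C)OC(=O)/C=C/c1ccc(O[Si](C)(C)C(C)(C)C)c(O[Si](C)(C)C(C)(C)C)c1 | intermediate (not isolated)
21 | (2E)-3-{3,4-bis[(tert-butyldimethylsilyl)oxy]phenyl}prop-2-enoic acid | OC(=O)/C=C/c1ccc(O[Si](C)(C)C(C)(C)C)c(O[Si](C)(C)C(C)(C)C)c1 | intermediate
22 | (1S)-1-[(2S,5R)-5-{(S)-[(tert-butyldimethylsilyl)oxy][(2R)-oxiran-2-yl]methyl}oxolan-2-yl]ethyl (2E)-3-{3,4-bis[(tert-butyldimethylsilyl)oxy]phenyl}prop-2-enoate | C[C@H](OC(=O)/C=C/c1ccc(O[Si](C)(C)C(C)(C)C)c(O[Si](C)(C)C(C)(C)C)c1)[C@@H]1CC[C@H]([C@H](O[Si](C)(C)C(C)(C)C)[C@H]2CO2)O1 | intermediate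
23 | ethyl propiolate | CCOC(=O)C#C | starting material
24 | ethyl 3-lithioprop-2-ynoate | [Li]C#CC(=O)OCC | intermediate (not isolated)
25 | ethyl (5R,6R)-6-[(tert-butyldimethylsilyl)oxy]-6-{(2R,5S)-5-[(1S)-1-{[(2E)-3-{3,4-bis[(tert-butyldimethylsilyl)oxy]phenyl}prop-2-enoyl]oxy}ethyl]oxolan-2-yl}-5-hydroxyhex-2-ynoate | C[C@H](OC(=O)/C=C/c1ccc(O[Si](C)(C)C(C)(C)C)c(O[Si](C)(C)C(C)(C)C)c1)[C@@H]1CC[C@H]([C@H](O[Si](C)(C)C(C)(C)C)[C@H](O)CC#CC(=O)OCC)O1 | intermediate
26 | ethyl (2Z,5R,6R)-6-[(tert-butyldimethylsilyl)oxy]-6-{(2R,5S)-5-[(1S)-1-{[(2E)-3-{3,4-bis[(tert-butyldimethylsilyl)oxy]phenyl}prop-2-enoyl]oxy}ethyl]oxolan-2-yl}-5-hydroxyhex-2-enoate | C[C@H](OC(=O)/C=C/c1ccc(O[Si](C)(C)C(C)(C)C)c(O[Si](C)(C)C(C)(C)C)c1)[C@@H]1CC[C@H]([C@H](O[Si](C)(C)C(C)(C)C)[C@H](O)C/C=C\C(=O)OCC)O1 | intermediate (not isolated)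
27 | (1S)-1-[(2S,5R)-5-{(S)-[(tert-butyldimethylsilyl)oxy][(2R)-6-oxo-3,6-dihydro-2H-pyran-2-yl]methyl}oxolan-2-yl]ethyl (2E)-3-{3,4-bis[(tert-butyldimethylsilyl)oxy]phenyl}prop-2-enoate | C[C@H](OC(=O)/C=C/c1ccc(O[Si](C)(C)C(C)(C)C)c(O[Si](C)(C)C(C)(C)C)c1)[C@@H]1CC[C@H]([C@H](O[Si](C)(C)C(C)(C)C)[C@H]2CC=CC(=O)O2)O1 | intermediate
28 | (1S)-1-[(2S,5R)-5-{(S)-hydroxy[(2R)-6-oxo-3,6-dihydro-2H-pyran-2-yl]methyl}oxolan-2-yl]ethyl (2E)-3-(3,4-dihydroxyphenyl)prop-2-enoate | C[C@H](OC(=O)/C=C/c1ccc(O)c(O)c1)[C@@H]1CC[C@H]([C@H](O)[C@H]2CC=CC(=O)O2)O1 | target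

Total step count: 16 (15 in the main line plus step 12 for acid 21).
Longest linear sequence: 15 steps (steps 1–11 and 13–16).

Steps most likely to fail

Step 5. What may go wrong: poor facial selectivity in the oxygen transfer to the lactone enolate, since 1,4-induction from C7 is weak and reagent control on a lactone enolate is not assured, so that much of the 10S epimer forms. Fallback (configuration corrected by SN2 inversion instead of by facial control): setting out from 7, the hydroxylation is run as above, the epimers are separated and the (3S,6R)-hydroxy lactone F1 is converted with Tf2O and pyridine in CH2Cl2 at −40 °C into the trans-triflate F2. CF3CO2Cs in butanone then displaces the triflate with inversion to give the (3R)-trifluoroacetate F3, whose labile ester is cleaved by methanol on work-up. The route is rejoined at 9.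

Step 7. What may go wrong: enolisation of the triflyloxy lactone before ring-opening (epimerisation at C10 or loss of triflic acid to the unsaturated lactone), or migration of the silyl group from O6 to O7 followed by closure through O6. Fallback (no carbonyl beside the leaving group; the ring is closed by epoxide opening): setting out from 9, LiBH4 in THF reduces the lactone to the 7,10,11-triol F4. Bu2SnO-catalysed tosylation (TsCl, Et3N) at the primary C11 hydroxyl gives the tosylate F5, and K2CO3 in MeOH gives the 10,11-epoxide F6 with C10 unchanged. Camphor-10-sulfonic acid in CH2Cl2 then triggers 5-exo opening by the C7 hydroxyl with inversion at C10 to the cis-oxolanylmethanol F7. Oxidation with TEMPO and PhI(OAc)2 in aqueous MeCN gives the acid F8, and Me3SiCHN2 in toluene/MeOH gives the methyl ester, rejoining the route at 12.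

Step 9. What may go wrong: insufficient facial selectivity in the hydride transfer, because the ring oxygen and the neighbouring silyl ether can bind borane and blur the large/small distinction at the ketone. Fallback (C11 set by C–C bond formation under chelation control instead of by carbonyl reduction): setting out from 12, iBu2AlH in toluene at −78 °C stops at the oxolane-2-carbaldehyde F9. MeMgBr with MgBr2·OEt2 in CH2Cl2 at −78 °C then adds to the five-membered magnesium chelate of ring oxygen and carbonyl oxygen from the side of the C10 hydrogen, which should give the 11S carbinol and rejoin the route at 15.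

Further compounds
F1 | step 5 | (3S,6R)-6-{(S)-[(tert-butyldimethylsilyl)oxy][(4R)-2,2-dimethyl-1,3-dioxolan-4-yl]methyl}-3-hydroxyoxan-2-one | O=C1[C@@H](O)CC[C@H]([C@H](O[Si](C)(C)C(C)(C)C)[C@H]2COC(C)(C)O2)O1
F2 | step 5 | (3S,6R)-6-{(S)-[(tert-butyldimethylsilyl)oxy][(4R)-2,2-dimethyl-1,3-dioxolan-4-yl]methyl}-2-oxooxan-3-yl trifluoromethanesulfonate | O=C1[C@@H](OS(=O)(=O)C(F)(F)F)CC[C@H]([C@H](O[Si](C)(C)C(C)(C)C)[C@H]2COC(C)(C)O2)O1
F3 | step 5 | (3R,6R)-6-{(S)-[(tert-butyldimethylsilyl)oxy][(4R)-2,2-dimethyl-1,3-dioxolan-4-yl]methyl}-2-oxooxan-3-yl trifluoroacetate | O=C1[C@H](OC(=O)C(F)(F)F)CC[C@H]([C@H](O[Si](C)(C)C(C)(C)C)[C@H]2COC(C)(C)O2)O1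
F4 | step 7 | (2R,5R,6S)-6-[(tert-butyldimethylsilyl)oxy]-6-[(4R)-2,2-dimethyl-1,3-dioxolan-4-yl]hexane-1,2,5-triol | OC[C@H](O)CC[C@@H](O)[C@H](O[Si](C)(C)C(C)(C)C)[C@H]1COC(C)(C)O1
F5 | step 7 | (2R,5R,6S)-6-[(tert-butyldimethylsilyl)oxy]-6-[(4R)-2,2-dimethyl-1,3-dioxolan-4-yl]-2,5-dihydroxyhexyl 4-methylbenzenesulfonate | Cc1ccc(cc1)S(=O)(=O)OC[C@H](O)CC[C@@H](O)[C@H](O[Si](C)(C)C(C)(C)C)[C@H]1COC(C)(C)O1
F6 | step 7 | (1S,2R)-1-[(tert-butyldimethylsilyl)oxy]-1-[(4R)-2,2-dimethyl-1,3-dioxolan-4-yl]-4-[(2R)-oxiran-2-yl]butan-2-ol | C1O[C@@H]1CC[C@@H](O)[C@H](O[Si](C)(C)C(C)(C)C)[C@H]2COC(C)(C)O2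
F7 | step 7 | [(2S,5R)-5-{(S)-[(tert-butyldimethylsilyl)oxy][(4R)-2,2-dimethyl-1,3-dioxolan-4-yl]methyl}oxolan-2-yl]methanol | OC[C@@H]1CC[C@H]([C@H](O[Si](C)(C)C(C)(C)C)[C@H]2COC(C)(C)O2)O1
F8 | step 7 | (2S,5R)-5-{(S)-[(tert-butyldimethylsilyl)oxy][(4R)-2,2-dimethyl-1,3-dioxolan-4-yl]methyl}oxolane-2-carboxylic acid | OC(=O)[C@@H]1CC[C@H]([C@H](O[Si](C)(C)C(C)(C)C)[C@H]2COC(C)(C)O2)O1
F9 | step 9 | (2S,5R)-5-{(S)-[(tert-butyldimethylsilyl)oxy][(4R)-2,2-dimethyl-1,3-dioxolan-4-yl]methyl}oxolane-2-carbaldehyde | O=C[C@@H]1CC[C@H]([C@H](O[Si](C)(C)C(C)(C)C)[C@H]2COC(C)(C)O2)O1
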